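The isochromanone is cut through benzene ring A. The ring's oxygen pattern (C5 methoxy, C6 and C8 oxygens, C7–H) is that of a 4-methoxy-1,3-bis(silyloxy)diene, and C4a/C8a are the two carbons of an alkynoate triple bond that already carries the C3/C4 stereodiad as a silyl ether and an acetate. A single Diels–Alder/aromatization therefore forms C5–C4a and C8–C8a, closes ring A, and places the ester at C8a within reach of the C3 oxygen for later lactone closure. The alkynoate comes from (R)-lactate and methyl propiolate by acylation, CBS reduction and acetylation; desilylative lactonization and C6 geranylation complete the target.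

Key step: step 8

Numbering used throughout: isochroman-1-one numbering, C1 lactone carbonyl, O2, C3 (methyl), C4 (acetoxy), C4a, C5 (OMe), C6 (O-geranyl), C7 (H), C8 (OH), C8a. The target is (3R,4R), i.e. 3,4-cis.

Assumption: the diene is prepared and used as its (1E,3Z) isomer, with the C4 methoxy group cis to the C3 silyloxy group and pointing away from the diene backbone. This is the geometry expected from γ-deprotonation, and only an outward methoxy allows the s-cis conformation needed for cycloaddition. The geometry at the ketene acetal end has no consequence.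

Step 1
Reactants: 1 methyl (R)-lactate
Product: 2 methyl (R)-2-(tert-butyldimethylsilyloxy)propanoate
Conditions: t-BuMe2SiCl, imidazole, DMF, 0 °C to rt
Reagents that add atoms: tert-butyldimethylsilyl chloride, CC(C)(C)[Si](C)(C)Cl
Why: Imidazole-promoted silyl ether formation on a secondary alcohol; the stereocenter (future C3) is not touched.

Step 2
Reactants: 2 methyl (R)-2-(tert-butyldimethylsilyloxy)propanoate
Product: 3 (R)-2-(tert-butyldimethylsilyloxy)-N-methoxy-N-methylpropanamide
Conditions: MeNH(OMe)·HCl, i-PrMgCl, THF, −20 to 0 °C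
Reagents that add atoms: N,O-dimethylhydroxylamine hydrochloride, CNOC.Cl
Why: Weinreb amide formation from an ester with the chloromagnesium amide of N,O-dimethylhydroxylamine, which runs at low temperature without enolizing the α-silyloxy center.

Step 3
Reactants: 3 (R)-2-(tert-butyldimethylsilyloxy)-N-methoxy-N-methylpropanamide, 4 methyl propiolate
Product: 7 methyl (5R)-5-(tert-butyldimethylsilyloxy)-4-oxohex-2-ynoate, via lithium methyl propiolate 5 (not isolated), via lithium hemiaminal alkoxide 6 (not isolated)
Conditions: 4, LiN(SiMe3)2, THF, −78 °C; then 3, −78 to −50 °C; inverse quench into cold 1 M HCl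
Reagents that add atoms: none
Why: Weinreb ketone synthesis, in which the acetylide adds once because the chelated tetrahedral adduct persists until the quench, which is done cold and inverse so that the released N,O-dimethylhydroxylamine cannot add to the ynone.

Step 4
Reactants: 7 methyl (5R)-5-(tert-butyldimethylsilyloxy)-4-oxohex-2-ynoate
Product: 9 methyl (4R,5R)-5-(tert-butyldimethylsilyloxy)-4-hydroxyhex-2-ynoate, via catecholborate ester 8 (not isolated)
Conditions: (S)-2-methyl-CBS-oxazaborolidine [(3aS)-1-methyl-3,3-diphenyltetrahydro-1H,3H-pyrrolo[1,2-c][1,3,2]oxazaborole, C18H20BNO] (0.2 equiv), catecholborane, CH2Cl2, −78 °C; MeOH, then pH 7 buffer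
Reagents that add atoms: none
Why: Corey–Bakshi–Shibata reduction in which the slim alkynyl group acts as the small substituent and the branched C5 group as the large one, so the (S)-catalyst should deliver hydride to the face giving the 4R carbinol (syn to the C5 silyloxy group), a sense reinforced by the Felkin–Anh preference of the α-silyloxy ketone (matched pair), while catecholborane at −78 °C leaves the ester and the electron-poor alkyne alone.

Step 5
Reactants: 9 methyl (4R,5R)-5-(tert-butyldimethylsilyloxy)-4-hydroxyhex-2-ynoate
Product: 10 methyl (4R,5R)-4-acetoxy-5-(tert-butyldimethylsilyloxy)hex-2-ynoate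
Conditions: Ac2O, pyridine, 4-(dimethylamino)pyridine (cat.), CH2Cl2, 0 °C
Reagents that add atoms: acetic anhydride, CC(=O)OC(C)=O
Why: Nucleophile-catalysed O-acylation of a secondary propargylic alcohol with retention at C4, the weak base and low temperature avoiding isomerization of the γ-oxygenated alkynoate.

Step 6
Reactants: 11 methyl 4-methoxyacetoacetate
Product: 12 methyl (2Z)-4-methoxy-3-(trimethylsilyloxy)but-2-enoate
Conditions: Me3SiCl, Et3N, hexane, rt
Reagents that add atoms: chlorotrimethylsilane, C[Si](C)(C)Cl
Why: Silyl enol ether formation on the conjugated enol of a β-ketoester; an E/Z mixture is acceptable because this double bond becomes the central single bond of the diene.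

Step 7
Reactants: 12 methyl (2Z)-4-methoxy-3-(trimethylsilyloxy)but-2-enoate
Product: 14 (1E,3Z)-1,4-dimethoxy-1,3-bis(trimethylsilyloxy)buta-1,3-diene, via lithium dienolate 13 (not isolated)
Conditions: LiN(i-Pr)2, THF, −78 °C; Me3SiCl, −78 to 0 °C; filtration through hexane under argon, used at once
Reagents that add atoms: chlorotrimethylsilane, C[Si](C)(C)Cl
Why: Kinetic γ-deprotonation of the vinylogous ester and O-silylation of the dienolate (the standard preparation of 1-alkoxy-1,3-bis(silyloxy)dienes), expected to place the C4 methoxy cis to the C3 silyloxy group.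

Step 8
Reactants: 10 methyl (4R,5R)-4-acetoxy-5-(tert-butyldimethylsilyloxy)hex-2-ynoate, 14 (1E,3Z)-1,4-dimethoxy-1,3-bis(trimethylsilyloxy)buta-1,3-diene
Product: 17 methyl 2-[(1R,2R)-1-acetoxy-2-(tert-butyldimethylsilyloxy)propyl]-4,6-dihydroxy-3-methoxybenzoate, via cyclohexa-1,4-diene cycloadduct 15 (not isolated), via aryl bis(trimethylsilyl) ether 16 (not isolated)
Conditions: 14 (2.5 equiv), toluene, 110 °C, sealed tube; then 1 M HCl, THF, 0 °C
Reagents that add atoms: none
Why: The electron-rich diene adds to the ester-polarized triple bond in an asynchronous normal-demand Diels–Alder cycloaddition, the methoxymethine terminus (future C5) bonding to the alkynoate β-carbon (C4a) ahead of the ketene acetal carbon (future C8) bonding to the α-carbon (C8a); cyclohexa-1,4-diene 15 then aromatizes by 1,4-loss of methanol (C8 methoxy, C5 hydrogen) and cold dilute acid removes the two aryl trimethylsilyl groups. The closest known reaction type is the Diels–Alder/aromatization of 1-alkoxy-1,3-bis(silyloxy)buta-1,3-dienes with alkynoates to give 4,6-dihydroxybenzoates, here applied to a 4-methoxy diene and a γ-acetoxy alkynoate. Ring A is closed by an intermolecular (4+2) cycloaddition that makes both ring bonds in one event, followed by elimination. No lasting stereocenter is created, since the two sp3 ring carbons of 15 are flattened on aromatization and the side-chain centers (future C3 and C4) take no part under these neutral thermal conditions. The step needs regioselectivity (C5 next to C4a), secured by pairing the diene terminus that receives electron density from the C3 silyloxy and ketene acetal oxygens with the β-carbon made electrophilic by the ester and by the inductive γ-acetoxy group. It also needs the methoxy to stay on C5, which follows because C8 carries no hydrogen and can aromatize only by giving up its own methoxy group.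

Step 9
Reactants: 17 methyl 2-[(1R,2R)-1-acetoxy-2-(tert-butyldimethylsilyloxy)propyl]-4,6-dihydroxy-3-methoxybenzoate
Product: 19 (3R,4R)-6,8-dihydroxy-5-methoxy-3-methyl-1-oxoisochroman-4-yl acetate, via hydroxy ester 18 (not isolated)
Conditions: HF·pyridine, THF, 0 °C to rt; then camphorsulfonic acid (cat.), toluene, 50 °C
Reagents that add atoms: none
Why: Fluoride cleavage of the secondary silyl ether under acidic conditions, where vicinal acetyl migration is slow, followed by acid-catalysed 6-exo-trig transesterification of the C3 hydroxyl onto the C8a methyl ester; C4 is blocked as its acetate, so only the six-membered lactone can form, and both stereocenters are retained.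

Step 10
Reactants: 19 (3R,4R)-6,8-dihydroxy-5-methoxy-3-methyl-1-oxoisochroman-4-yl acetate, 20 geranyl bromide
Product: 21 (3R,4R)-6-[(2E)-3,7-dimethylocta-2,6-dienyloxy]-8-hydroxy-5-methoxy-3-methyl-1-oxoisochroman-4-yl acetate (CNP0251645.2)
Conditions: K2CO3 (1.2 equiv), 20 (1.05 equiv), acetone, rt
Reagents that add atoms: none
Why: Williamson ether synthesis (SN2 at the primary allylic bromide) in which the C8 phenol is held in a hydrogen bond to the lactone carbonyl, so the more acidic and accessible C6 phenoxide is alkylated, with the E-alkene unchanged and the acid-sensitive geranyl ether introduced only after all acidic steps.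

Compound list
1 | methyl (R)-lactate | COC(=O)[C@@H](C)O | starting material
2 | methyl (R)-2-(tert-butyldimethylsilyloxy)propanoate | COC(=O)[C@@H](C)O[Si](C)(C)C(C)(C)C | intermediate
3 | (R)-2-(tert-butyldimethylsilyloxy)-N-methoxy-N-methylpropanamide | CON(C)C(=O)[C@@H](C)O[Si](C)(C)C(C)(C)C | intermediate
4 | methyl propiolate | C#CC(=O)OC | starting material
5 | lithium methyl propiolate (methyl 3-lithioprop-2-ynoate) | [Li]C#CC(=O)OC | intermediate
6 | methyl (5R)-5-(tert-butyldimethylsilyloxy)-4-(lithiooxy)-4-[methoxy(methyl)amino]hex-2-ynoate (C4 epimers) | COC(=O)C#CC(O[Li])(N(C)OC)[C@@H](C)O[Si](C)(C)C(C)(C)C | intermediate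
7 | methyl (5R)-5-(tert-butyldimethylsilyloxy)-4-oxohex-2-ynoate | COC(=O)C#CC(=O)[C@@H](C)O[Si](C)(C)C(C)(C)C | intermediate
8 | methyl (4R,5R)-4-(1,3,2-benzodioxaborol-2-yloxy)-5-(tert-butyldimethylsilyloxy)hex-2-ynoate | COC(=O)C#C[C@@H](OB1Oc2ccccc2O1)[C@@H](C)O[Si](C)(C)C(C)(C)C | intermediate
9 | methyl (4R,5R)-5-(tert-butyldimethylsilyloxy)-4-hydroxyhex-2-ynoate | COC(=O)C#C[C@@H](O)[C@@H](C)O[Si](C)(C)C(C)(C)C | intermediate
10 | methyl (4R,5R)-4-acetoxy-5-(tert-butyldimethylsilyloxy)hex-2-ynoate | COC(=O)C#C[C@@H](OC(C)=O)[C@@H](C)O[Si](C)(C)C(C)(C)C | intermediate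
11 | methyl 4-methoxyacetoacetate | COCC(=O)CC(=O)OC | starting material
12 | methyl (2Z)-4-methoxy-3-(trimethylsilyloxy)but-2-enoate | COC(=O)/C=C(/COC)O[Si](C)(C)C | intermediate
13 | lithium dienolate of 12 (lithium 1,4-dimethoxy-3-(trimethylsilyloxy)buta-1,3-dien-1-olate) | CO/C=C(O[Si](C)(C)C)/C=C(\OC)O[Li] | intermediate
14 | (1E,3Z)-1,4-dimethoxy-1,3-bis(trimethylsilyloxy)buta-1,3-diene | CO/C=C(O[Si](C)(C)C)/C=C(\OC)O[Si](C)(C)C | intermediate
15 | methyl 2-[(1R,2R)-1-acetoxy-2-(tert-butyldimethylsilyloxy)propyl]-3,6-dimethoxy-4,6-bis(trimethylsilyloxy)cyclohexa-1,4-diene-1-carboxylate (mixture at ring C3 and C6) | COC(=O)C1=C([C@@H](OC(C)=O)[C@@H](C)O[Si](C)(C)C(C)(C)C)C(OC)C(O[Si](C)(C)C)=CC1(OC)O[Si](C)(C)C | intermediate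
16 | methyl 2-[(1R,2R)-1-acetoxy-2-(tert-butyldimethylsilyloxy)propyl]-3-methoxy-4,6-bis(trimethylsilyloxy)benzoate | COC(=O)c1c(O[Si](C)(C)C)cc(O[Si](C)(C)C)c(OC)c1[C@@H](OC(C)=O)[C@@H](C)O[Si](C)(C)C(C)(C)C | intermediate
17 | methyl 2-[(1R,2R)-1-acetoxy-2-(tert-butyldimethylsilyloxy)propyl]-4,6-dihydroxy-3-methoxybenzoate | COC(=O)c1c(O)cc(O)c(OC)c1[C@@H](OC(C)=O)[C@@H](C)O[Si](C)(C)C(C)(C)C | intermediate
18 | methyl 2-[(1R,2R)-1-acetoxy-2-hydroxypropyl]-4,6-dihydroxy-3-methoxybenzoate | COC(=O)c1c(O)cc(O)c(OC)c1[C@@H](OC(C)=O)[C@@H](C)O | intermediate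
19 | (3R,4R)-6,8-dihydroxy-5-methoxy-3-methyl-1-oxoisochroman-4-yl acetate | COc1c(O)cc(O)c2c1[C@@H](OC(C)=O)[C@@H](C)OC2=O | intermediate
20 | geranyl bromide | CC(C)=CCC/C(C)=C/CBr | starting material
21 | (3R,4R)-6-[(2E)-3,7-dimethylocta-2,6-dienyloxy]-8-hydroxy-5-methoxy-3-methyl-1-oxoisochroman-4-yl acetate (CNP0251645.2) | COc1c(OC/C=C(\C)CCC=C(C)C)cc(O)c2c1[C@@H](OC(C)=O)[C@@H](C)OC2=O | target

Total step count: 10 steps.
Longest linear sequence: 8 steps (steps 1 to 5, then 8, 9 and 10) from methyl (R)-lactate; steps 6 and 7 form the diene branch.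

Steps most likely to fail

Step 8. Bond formation between the methoxy-bearing diene terminus and the branched β-carbon of the alkynoate may be too slow to compete with thermal decay of the open-chain diene (silyl migration, hydrolysis, oligomerization), or the diene may stay largely in the unreactive s-trans form. The fallback sets out from 10 and comes back at 17; it builds ring A by an Alder–Rickert sequence with a diene locked s-cis in a ring. Methoxyacetone and methyl acrylate (KOt-Bu, THF/t-BuOH) should undergo Michael addition at the methoxy-bearing α-carbon to give methyl 4-methoxy-5-oxohexanoate F1, which closes under the same base by Claisen condensation to 4-methoxycyclohexane-1,3-dione F2. Me3SiOTf and Et3N (Et2O, 0 °C) convert this into 4-methoxy-1,3-bis(trimethylsilyloxy)cyclohexa-1,3-diene F3. Heating F3 with 10 (toluene, 110 °C) should give, with the same regiochemistry, methyl 3-[(1R,2R)-1-acetoxy-2-(tert-butyldimethylsilyloxy)propyl]-4-methoxy-1,5-bis(trimethylsilyloxy)bicyclo[2.2.2]octa-2,5-diene-2-carboxylate F4. On further heating (xylene, 140–150 °C) this expels ethene by retro-Diels–Alder reaction to give 16, and the acid work-up of step 8 delivers 17.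

Step 3. The thermally fragile lithium acetylide may decompose before it acylates the hindered amide, or the released hydroxylamine may add to the ynone during the quench. The fallback sets out from 2 and comes back at 7; it replaces acylation by aldehyde addition and oxidation. Reduction of 2 with i-Bu2AlH (CH2Cl2, −78 °C) gives (R)-2-(tert-butyldimethylsilyloxy)propanal F5, used crude. Addition of 5 (THF, −78 °C) gives methyl (5R)-5-(tert-butyldimethylsilyloxy)-4-hydroxyhex-2-ynoate as a mixture of C4 epimers F6. Dess–Martin periodinane (NaHCO3, CH2Cl2, rt) oxidizes both epimers to 7.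

Step 4. Facial discrimination may be insufficient, or conjugate reduction or hydroboration of the doubly activated alkyne may compete. The fallback sets out from 7 and comes back at 10; it is stereoconvergent and needs no selective reduction. Luche reduction (NaBH4, CeCl3·7H2O, MeOH, −78 °C) gives both C4 carbinols, 9 and methyl (4S,5R)-5-(tert-butyldimethylsilyloxy)-4-hydroxyhex-2-ynoate F7, which are separated by chromatography. Carbinol 9 is acetylated as in step 5 with retention. F7 is converted into the same acetate 10 by Mitsunobu reaction with acetic acid (PPh3, diisopropyl azodicarboxylate, toluene, 0 °C) with inversion at C4.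

Further compounds
F1 | step 8 | methyl 4-methoxy-5-oxohexanoate (racemic) | COC(=O)CCC(OC)C(C)=O
F2 | step 8 | 4-methoxycyclohexane-1,3-dione (racemic) | COC1CCC(=O)CC1=O
F3 | step 8 | 4-methoxy-1,3-bis(trimethylsilyloxy)cyclohexa-1,3-diene | COC1=C(O[Si](C)(C)C)C=C(O[Si](C)(C)C)CC1
F4 | step 8 | methyl 3-[(1R,2R)-1-acetoxy-2-(tert-butyldimethylsilyloxy)propyl]-4-methoxy-1,5-bis(trimethylsilyloxy)bicyclo[2.2.2]octa-2,5-diene-2-carboxylate (bridgehead diastereomers) | COC(=O)C1=C([C@@H](OC(C)=O)[C@@H](C)O[Si](C)(C)C(C)(C)C)C2(OC)CCC1(O[Si](C)(C)C)C=C2O[Si](C)(C)C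
F5 | step 3 | (R)-2-(tert-butyldimethylsilyloxy)propanal | O=C[C@@H](C)O[Si](C)(C)C(C)(C)C
F6 | step 3 | methyl (5R)-5-(tert-butyldimethylsilyloxy)-4-hydroxyhex-2-ynoate (C4 epimer mixture) | COC(=O)C#CC(O)[C@@H](C)O[Si](C)(C)C(C)(C)C
F7 | step 4 | methyl (4S,5R)-5-(tert-butyldimethylsilyloxy)-4-hydroxyhex-2-ynoate | COC(=O)C#C[C@H](O)[C@@H](C)O[Si](C)(C)C(C)(C)C
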